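**Plan**
- Retrosynthesis: remove the 13 O‑benzyl groups; cut O1–C2 and C3–C4 of the upper pyran ring together (retro oxa‑[4+2]) into an o‑quinone methide O1=C8a–C4a=C4, which already carries C8 of the catechin unit on C4, and a (Z)‑enol gallate (C2=C3); cut C4–C8 into an 8‑lithiocatechin and an A‑ring salicylaldehyde; cut the enol ester into an arylacetylene and tribenzylgallic acid.
- Forward: (+)‑catechin is perbenzylated, brominated at C8, lithiated and added to the A‑ring aldehyde; desilylation gives the o‑hydroxy‑diarylmethanol. Ru‑catalysed addition of the acid to the alkyne gives the Z‑enol ester. The cycloaddition then closes the upper C ring, the only ring built in the route, and hydrogenolysis ends it.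
- Enabling feature: C4 of the upper unit is a methine flanked by two phloroglucinol‑type rings and sits ortho to the phenolic O1 on the A ring, so C4–C4a–C8a–O1 ionises easily to a heterodiene; C2(aryl)–C3(O‑galloyl), cis in the target, maps onto a Z‑β‑acyloxystyrene.
- Stereochemistry: lower‑unit C2/C3 come from (+)‑catechin. Upper 2,3‑cis comes from the Z alkene (suprafacial addition), 3,4‑trans from exo placement of the acyloxy group, and the absolute sense from a chiral phosphoric acid; facial isomers are diastereomers and separable.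

Key step: step 10

Assumption: the phosphoric acid of step 10 is written as (R)‑TRIP; because 10 is already enantiopure the two catalyst antipodes form a matched and a mismatched pair, and the antipode that proves matched for the (2R,3R,4R) face is the one meant.

**Step 1**
Reactants: 1 (+)‑catechin
Product: 2 5,7,3',4'‑tetra‑O‑benzyl‑(+)‑catechin
Conditions: BnBr (4.4 equiv), K2CO3, DMF, 0 °C → rt
Reagents that add atoms: benzyl bromide, BrCc1ccccc1
Why: Williamson etherification in which K2CO3 deprotonates only the four phenols, so the secondary 3‑OH stays free and no stereocenter is touched.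

**Step 2**
Reactants: 2 5,7,3',4'‑tetra‑O‑benzyl‑(+)‑catechin
Product: 3 3,5,7,3',4'‑penta‑O‑benzyl‑(+)‑catechin
Conditions: NaH, BnBr, cat. Bu4NI, DMF, 0 °C → rt
Reagents that add atoms: benzyl bromide, BrCc1ccccc1
Why: Williamson etherification of the secondary alkoxide removes the last acidic proton before the organolithium step and leaves C2 and C3 unchanged.

**Step 3**
Reactants: 3 3,5,7,3',4'‑penta‑O‑benzyl‑(+)‑catechin
Product: 4 8‑bromo‑3,5,7,3',4'‑penta‑O‑benzyl‑(+)‑catechin
Conditions: NBS (1.0 equiv), CH2Cl2, −40 → 0 °C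
Reagents that add atoms: N‑bromosuccinimide, O=C1CCC(=O)N1Br
Why: Electrophilic aromatic bromination, which in 5,7‑di‑O‑benzyl flavans goes to C8 in preference to C6 and stops at the monobromide with one equivalent at low temperature.

**Step 4**
Reactants: 5 2,4,6‑trihydroxybenzaldehyde
Product: 6 2,4‑bis(benzyloxy)‑6‑hydroxybenzaldehyde
Conditions: BnBr (2.1 equiv), K2CO3, DMF, rt
Reagents that add atoms: benzyl bromide, BrCc1ccccc1
Why: Williamson etherification under weak base, in which the 4‑OH reacts first and, once one ortho‑OH is benzylated, the other is held by a hydrogen bond to the formyl group and stays free.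

**Step 5**
Reactants: 6 2,4‑bis(benzyloxy)‑6‑hydroxybenzaldehyde
Product: 7 2,4‑bis(benzyloxy)‑6‑(tert‑butyldimethylsilyloxy)benzaldehyde
Conditions: TBSCl, imidazole, cat. DMAP, DMF, rt
Reagents that add atoms: tert‑butyldimethylsilyl chloride, CC(C)(C)[Si](C)(C)Cl
Why: Silylation of the phenol gives an aryl silyl ether that tolerates the aryllithium and can later be removed by fluoride without acid.

**Step 6**
Reactants: 4 8‑bromo‑3,5,7,3',4'‑penta‑O‑benzyl‑(+)‑catechin; 7 2,4‑bis(benzyloxy)‑6‑(tert‑butyldimethylsilyloxy)benzaldehyde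
Product: 9 silyl‑protected diarylmethanol (carbinol epimers), via 8‑lithio‑penta‑O‑benzylcatechin 8 (not isolated)
Conditions: n‑BuLi (1.05 equiv), THF, −78 °C; then 7 (1.2 equiv), −78 °C; sat. aq NH4Cl at −78 °C
Reagents that add atoms: none
Why: Bromine–lithium exchange followed by 1,2‑addition of the aryllithium to the aldehyde forms the interflavan C4–C8 bond with complete C8 regiocontrol; the new carbinol center forms as a mixture and is erased in step 10.

**Step 7**
Reactants: 9 silyl‑protected diarylmethanol (carbinol epimers)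
Product: 10 2‑[hydroxy(penta‑O‑benzylcatechin‑8‑yl)methyl]‑3,5‑bis(benzyloxy)phenol (carbinol epimers)
Conditions: TBAF (1.1 equiv), AcOH (1.1 equiv), THF, 0 °C; Et3N‑deactivated silica
Reagents that add atoms: none
Why: Buffered fluoride desilylation frees the phenol (from either oxygen, should the silyl group have migrated to the carbinol) without ionising the acid‑labile diarylmethanol.

**Step 8**
Reactants: 11 3,4,5‑tris(benzyloxy)benzaldehyde
Product: 12 5‑ethynyl‑1,2,3‑tris(benzyloxy)benzene
Conditions: Ohira–Bestmann reagent, K2CO3, MeOH/THF, rt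
Reagents that add atoms: dimethyl (1‑diazo‑2‑oxopropyl)phosphonate, COP(=O)(OC)C(=[N+]=[N-])C(C)=O
Why: Seyferth–Gilbert homologation in the Ohira–Bestmann variant converts the aldehyde into the terminal alkyne under mild base that benzyl ethers tolerate.

**Step 9**
Reactants: 12 5‑ethynyl‑1,2,3‑tris(benzyloxy)benzene; 13 3,4,5‑tris(benzyloxy)benzoic acid
Product: 14 (Z)‑2‑[3,4,5‑tris(benzyloxy)phenyl]vinyl 3,4,5‑tris(benzyloxy)benzoate
Conditions: [Ru(methallyl)2(dppb)] (2 mol %), toluene, 65 °C
Reagents that add atoms: none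
Why: Ruthenium‑catalysed anti‑Markovnikov hydro‑oxycarbonylation of a terminal arylalkyne through a vinylidene intermediate is a reaction type that delivers (Z)‑enol esters, and this Z geometry is what later becomes the 2,3‑cis relationship.

**Step 10**
Reactants: 10 2‑[hydroxy(penta‑O‑benzylcatechin‑8‑yl)methyl]‑3,5‑bis(benzyloxy)phenol; 14 (Z)‑enol gallate
Product: 16 trideca‑O‑benzyl derivative of the target, via o‑quinone methide 15 (not isolated)
Conditions: 14 (2.5 equiv), (R)‑TRIP (10 mol %), 5 Å MS, toluene, −20 °C → rt; chromatography to remove minor diastereomers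
Reagents that add atoms: none
Why: Proposed new method: the phosphoric acid dehydrates 10 to the o‑quinone methide 15 (O1=C8a–C4a=C4, held to the phosphate by hydrogen bonding or ion pairing), which should add to the Z‑enol ester in an asynchronous inverse‑electron‑demand oxa‑[4+2] cycloaddition in which C3–C4 bonding leads and O1–C2 closure follows within the same suprafacial event. The closest known reaction type is the Brønsted‑acid‑catalysed (including chiral phosphoric acid) hetero‑Diels–Alder reaction of o‑hydroxybenzhydrol‑derived o‑quinone methides with styrenes and β‑substituted styrenes to give 2‑aryl chromans; new here are the β‑acyloxystyrene as 2π partner and the flavanyl group on the methide carbon. The one ring formed, the upper dihydropyran, is closed by intermolecular [4+2] annulation that makes two σ bonds, C3–C4 and then O1–C2 by six‑membered closure of the A‑ring oxygen onto the developing benzylic C2 cation. C2 and C3 should be set cis by the Z geometry of the dienophile, and C4 trans to C3 because the galloyloxy group takes the exo position away from the C5 benzyloxy group and from the twisted, di‑ortho‑substituted aryl on C4 (the same steric preference that gives 3,4‑trans chromans from β‑substituted styrenes). The absolute sense (2R,3R,4R) should be set by the face of 15 left open by the chiral phosphate in a matched pairing with the catechin unit, and any facial isomer is a diastereomer that chromatography removes. The step needs regioselectivity (aryl‑bearing carbon to O1), which the 4‑benzyloxyphenyl donor should secure because it stabilises positive charge at C2 far better than the weakly donating acyloxy group would at C3, and it needs to stay concerted, which the non‑polar solvent, low temperature and tight ion pair are chosen to favour.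

**Step 11**
Reactants: 16 trideca‑O‑benzyl derivative of the target
Product: 17 epigallocatechin 3‑O‑gallate‑(4β→8)‑catechin (target)
Conditions: H2 (1 atm), 20% Pd(OH)2/C, THF/MeOH/H2O, rt; Sephadex LH‑20
Reagents that add atoms: none
Why: Hydrogenolysis over Pearlman's catalyst should cleave all thirteen benzyl ethers (twelve aryl, one alkyl) while the gallate ester, the interflavan bond and all five stereocenters are unaffected, as in standard proanthocyanidin end‑games.

**Compound list**
1 | (+)‑catechin (2R,3S) | Oc1cc(O)c2c(c1)O[C@H](c1ccc(O)c(O)c1)[C@@H](O)C2 | starting material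
2 | 5,7,3',4'‑tetra‑O‑benzyl‑(+)‑catechin | c1ccccc1COc1cc(OCc3ccccc3)c2c(c1)O[C@H](c1ccc(OCc3ccccc3)c(OCc3ccccc3)c1)[C@@H](O)C2 | intermediate
3 | 3,5,7,3',4'‑penta‑O‑benzyl‑(+)‑catechin | c1ccccc1COc1cc(OCc3ccccc3)c2c(c1)O[C@H](c1ccc(OCc3ccccc3)c(OCc3ccccc3)c1)[C@@H](OCc1ccccc1)C2 | intermediate
4 | 8‑bromo‑3,5,7,3',4'‑penta‑O‑benzyl‑(+)‑catechin | c1ccccc1COc1cc(OCc3ccccc3)c2c(c1Br)O[C@H](c1ccc(OCc3ccccc3)c(OCc3ccccc3)c1)[C@@H](OCc1ccccc1)C2 | intermediate
5 | 2,4,6‑trihydroxybenzaldehyde | O=Cc1c(O)cc(O)cc1O | starting material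
6 | 2,4‑bis(benzyloxy)‑6‑hydroxybenzaldehyde | O=Cc1c(O)cc(OCc2ccccc2)cc1OCc1ccccc1 | intermediate
7 | 2,4‑bis(benzyloxy)‑6‑(tert‑butyldimethylsilyloxy)benzaldehyde | O=Cc1c(O[Si](C)(C)C(C)(C)C)cc(OCc2ccccc2)cc1OCc1ccccc1 | intermediate
8 | 8‑lithio‑3,5,7,3',4'‑penta‑O‑benzyl‑(+)‑catechin (not isolated) | c1ccccc1COc1cc(OCc3ccccc3)c2c(c1[Li])O[C@H](c1ccc(OCc3ccccc3)c(OCc3ccccc3)c1)[C@@H](OCc1ccccc1)C2 | intermediate
9 | [2,4‑bis(benzyloxy)‑6‑(tert‑butyldimethylsilyloxy)phenyl](3,5,7,3',4'‑penta‑O‑benzylcatechin‑8‑yl)methanol, carbinol epimers | OC(c1c(O[Si](C)(C)C(C)(C)C)cc(OCc2ccccc2)cc1OCc1ccccc1)c1c(OCc2ccccc2)cc(OCc2ccccc2)c2c1O[C@H](c1ccc(OCc3ccccc3)c(OCc3ccccc3)c1)[C@@H](OCc1ccccc1)C2 | intermediate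
10 | 2‑[hydroxy(3,5,7,3',4'‑penta‑O‑benzylcatechin‑8‑yl)methyl]‑3,5‑bis(benzyloxy)phenol, carbinol epimers | OC(c1c(O)cc(OCc2ccccc2)cc1OCc1ccccc1)c1c(OCc2ccccc2)cc(OCc2ccccc2)c2c1O[C@H](c1ccc(OCc3ccccc3)c(OCc3ccccc3)c1)[C@@H](OCc1ccccc1)C2 | intermediate
11 | 3,4,5‑tris(benzyloxy)benzaldehyde | O=Cc1cc(OCc2ccccc2)c(OCc2ccccc2)c(OCc2ccccc2)c1 | starting material
12 | 5‑ethynyl‑1,2,3‑tris(benzyloxy)benzene | C#Cc1cc(OCc2ccccc2)c(OCc2ccccc2)c(OCc2ccccc2)c1 | intermediate
13 | 3,4,5‑tris(benzyloxy)benzoic acid | OC(=O)c1cc(OCc2ccccc2)c(OCc2ccccc2)c(OCc2ccccc2)c1 | starting material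
14 | (Z)‑2‑[3,4,5‑tris(benzyloxy)phenyl]vinyl 3,4,5‑tris(benzyloxy)benzoate | O=C(O/C=C\c1cc(OCc2ccccc2)c(OCc2ccccc2)c(OCc2ccccc2)c1)c1cc(OCc2ccccc2)c(OCc2ccccc2)c(OCc2ccccc2)c1 | intermediate
15 | 3,5‑bis(benzyloxy)‑6‑[(penta‑O‑benzylcatechin‑8‑yl)methylidene]cyclohexa‑2,4‑dienone (o‑quinone methide, not isolated) | O=C1C=C(OCc2ccccc2)C=C(OCc2ccccc2)C1=Cc1c(OCc2ccccc2)cc(OCc2ccccc2)c2c1O[C@H](c1ccc(OCc3ccccc3)c(OCc3ccccc3)c1)[C@@H](OCc1ccccc1)C2 | intermediate
16 | 5,7,3',4',5'‑penta‑O‑benzyl‑3‑O‑(3,4,5‑tri‑O‑benzylgalloyl)epigallocatechin‑(4β→8)‑3,5,7,3',4'‑penta‑O‑benzylcatechin | O=C(O[C@@H]1[C@@H](c2c(OCc4ccccc4)cc(OCc4ccccc4)c3c2O[C@H](c2ccc(OCc4ccccc4)c(OCc4ccccc4)c2)[C@@H](OCc2ccccc2)C3)c2c(OCc3ccccc3)cc(OCc3ccccc3)cc2O[C@@H]1c1cc(OCc2ccccc2)c(OCc2ccccc2)c(OCc2ccccc2)c1)c1cc(OCc2ccccc2)c(OCc2ccccc2)c(OCc2ccccc2)c1 | intermediate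
17 | epigallocatechin 3‑O‑gallate‑(4β→8)‑catechin (upper unit 2R,3R,4R; lower unit 2R,3S) | O=C(O[C@@H]1[C@@H](c2c(O)cc(O)c3c2O[C@H](c2ccc(O)c(O)c2)[C@@H](O)C3)c2c(O)cc(O)cc2O[C@@H]1c1cc(O)c(O)c(O)c1)c1cc(O)c(O)c(O)c1 | target

**Totals**
Total step count: 11. Longest linear sequence: 7 (steps 1, 2, 3, 6, 7, 10, 11).

**Steps most likely to fail**

Step 10. The cycloaddition may leave the concerted path: a stepwise cationic addition allows rotation about C2–C3 before ring closure and erodes the 2,3‑cis relationship. It may also show poor exo/endo or facial discrimination, or the acyloxy‑deactivated alkene may be outpaced by Friedel–Crafts self‑condensation of the quinone methide. The fallback, all known chemistry, gives up building the ring and takes it from the chiral pool. It sets out from compound 3 and from purchased (−)‑epigallocatechin gallate F1. Perbenzylation of F1 (BnBr, K2CO3, DMF) should give octa‑O‑benzyl‑epigallocatechin gallate F2. Benzylic oxidation at C4 with DDQ in the presence of 2‑ethoxyethanol (CH2Cl2, rt) should give the 4β‑(2‑ethoxyethoxy) ether F3. TMSOTf‑promoted Friedel–Crafts coupling of F3 with an excess of 3 (CH2Cl2, −78 °C) should then give 16 by attack of C8 on the C4 cation anti to the 3‑acyloxy group, and the route is rejoined at compound 16.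

Step 6. The 1,2‑addition joins two di‑ortho‑substituted partners and may be slow, leaving room for proton transfer; O‑to‑O silyl migration followed by premature elimination to the quinone methide could also lead to a second aryl addition. The fallback sets out from compound 4 (through aryllithium 8) and comes back at compound 10, so that steps 5 and 7 are no longer needed. Aryllithium 8 is quenched with DMF to give 8‑formyl‑3,5,7,3',4'‑penta‑O‑benzylcatechin F4. The bromomagnesium phenoxide of purchased 3,5‑bis(benzyloxy)phenol F5 (EtMgBr, toluene) is then condensed with F4 in an ortho‑specific, chelation‑directed hydroxyalkylation of Casiraghi type, which should give 10 directly.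

Step 4. Partial alkylation may be unselective, with over‑ and under‑benzylation and C‑benzylation of the phloroglucinol nucleus. The fallback sets out from purchased 1,3,5‑tris(benzyloxy)benzene F6 and comes back at compound 6. Vilsmeier–Haack formylation (POCl3, DMF) should give 2,4,6‑tris(benzyloxy)benzaldehyde F7 as the only possible regioisomer. MgBr2·OEt2 (toluene/Et2O) should then remove one benzyl group ortho to the formyl group by chelation‑assisted cleavage to give 6.

**Further compounds**
F1 | step 10 | (−)‑epigallocatechin gallate (purchased) | O=C(O[C@@H]1Cc2c(O)cc(O)cc2O[C@@H]1c1cc(O)c(O)c(O)c1)c1cc(O)c(O)c(O)c1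
F2 | step 10 | octa‑O‑benzyl‑epigallocatechin gallate | O=C(O[C@@H]1Cc2c(OCc3ccccc3)cc(OCc3ccccc3)cc2O[C@@H]1c1cc(OCc2ccccc2)c(OCc2ccccc2)c(OCc2ccccc2)c1)c1cc(OCc2ccccc2)c(OCc2ccccc2)c(OCc2ccccc2)c1
F3 | step 10 | 4β‑(2‑ethoxyethoxy)‑octa‑O‑benzyl‑epigallocatechin gallate | O=C(O[C@@H]1[C@@H](OCCOCC)c2c(OCc3ccccc3)cc(OCc3ccccc3)cc2O[C@@H]1c1cc(OCc2ccccc2)c(OCc2ccccc2)c(OCc2ccccc2)c1)c1cc(OCc2ccccc2)c(OCc2ccccc2)c(OCc2ccccc2)c1
F4 | step 6 | 8‑formyl‑3,5,7,3',4'‑penta‑O‑benzyl‑(+)‑catechin | c1ccccc1COc1cc(OCc3ccccc3)c2c(c1C=O)O[C@H](c1ccc(OCc3ccccc3)c(OCc3ccccc3)c1)[C@@H](OCc1ccccc1)C2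
F5 | step 6 | 3,5‑bis(benzyloxy)phenol (purchased) | Oc1cc(OCc2ccccc2)cc(OCc2ccccc2)c1
F6 | step 4 | 1,3,5‑tris(benzyloxy)benzene (purchased) | c1ccccc1COc1cc(OCc2ccccc2)cc(OCc2ccccc2)c1
F7 | step 4 | 2,4,6‑tris(benzyloxy)benzaldehyde | O=Cc1c(OCc2ccccc2)cc(OCc2ccccc2)cc1OCc1ccccc1
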